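With C1 the ester-bearing carbinol, C2 the hydroxyl carbinol, C3 the CH2, C4 the ring-fusion sp2 carbon, C5 the adjacent =CH, C6 the carbonyl, C7 the enol carbon, C8 the next =CH, C9 the quaternary carbon and C10 the CH(CH3), ring B (C4–C5–C6–C7–C8–C9) is read as a masked cyclohexa-1,4-diene. Its C4=C5 bond comes from a terminal alkyne and its C9=C8–C7=C6 unit from a 1,3-diene, tied together by ring A atoms C10–C1–C2–C3. One zerovalent-nickel [4+2] cycloaddition forms C4–C9 and C5–C6, making both rings and quaternary C9. The precursor, a (7E)-6,7-dimethyldeca-7,9-dien-1-yne, carries C1 as an acetoxy carbinol, not a ketone, so C10 cannot enolise and both tether substituents sit equatorial.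

Key step: step 9

Remark: Felkin–Anh addition in step 7 is assumed to give the (5R) carbinol as the major epimer, which is the one carried on; bicyclic compounds are named on the naphthalene frame, and C-labels in the Why lines are those defined above.

Step 1
Reactants: 1 methyl (S)-3-hydroxy-2-methylpropanoate
Product: 2 methyl (S)-3-[(tert-butyldimethylsilyl)oxy]-2-methylpropanoate
Conditions: TBSCl, imidazole, CH2Cl2, 0 °C to rt
Reagents that add atoms: tert-butyldimethylsilyl chloride, CC(C)(C)[Si](C)(C)Cl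
Why: Imidazole-promoted silylation of the primary alcohol is fast and leaves the ester and the α-stereocentre (future C10) untouched.

Step 2
Reactants: 2 methyl (S)-3-[(tert-butyldimethylsilyl)oxy]-2-methylpropanoate
Product: 3 (S)-3-[(tert-butyldimethylsilyl)oxy]-2-methylpropanal
Conditions: i-Bu2AlH, CH2Cl2, −78 °C
Reagents that add atoms: none
Why: At −78 °C the aluminium hemiacetal from a single hydride addition survives until work-up, so this standard ester half-reduction stops at the aldehyde without enolising the α-centre.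

Step 3
Reactants: 3 (S)-3-[(tert-butyldimethylsilyl)oxy]-2-methylpropanal
Product: 4 (R)-tert-butyldimethyl[(2-methylbut-3-yn-1-yl)oxy]silane
Conditions: dimethyl (1-diazo-2-oxopropyl)phosphonate, K2CO3, MeOH, 0 °C to rt
Reagents that add atoms: dimethyl (1-diazo-2-oxopropyl)phosphonate, CC(=O)C(=[N+]=[N-])P(=O)(OC)OC
Why: Ohira–Bestmann homologation, in which the diazomethylphosphonate anion made in situ adds to the aldehyde and the diazoalkene loses N2 with 1,2-hydrogen shift to the terminal alkyne, is mild enough for this α-branched aldehyde.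

Step 4
Reactants: 4 (R)-tert-butyldimethyl[(2-methylbut-3-yn-1-yl)oxy]silane; 5 bromoethene
Product: 7 (R,E)-tert-butyl[(2,3-dimethylhexa-3,5-dien-1-yl)oxy]dimethylsilane, via alkenyldimethylalane 6 (not isolated)
Conditions: AlMe3, Cp2ZrCl2 (cat.), CH2Cl2, 0 °C to rt; then 5, ZnCl2, Pd(PPh3)4 (cat.), THF, rt
Reagents that add atoms: trimethylaluminium, C[Al](C)C
Why: Negishi zirconium-catalysed carboalumination adds CH3 and Al syn across the terminal alkyne (methyl on the internal carbon, future C9), and palladium–zinc cross-coupling of the alkenylalane with bromoethene proceeds with retention, fixing the (E) trisubstituted diene in one pot.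

Step 5
Reactants: 7 (R,E)-tert-butyl[(2,3-dimethylhexa-3,5-dien-1-yl)oxy]dimethylsilane
Product: 8 (R,E)-2,3-dimethylhexa-3,5-dien-1-ol
Conditions: Bu4NF, THF, 0 °C to rt
Reagents that add atoms: none
Why: Fluoride cleaves the Si–O bond (standard desilylation) without touching the diene.

Step 6
Reactants: 8 (R,E)-2,3-dimethylhexa-3,5-dien-1-ol
Product: 9 (R,E)-2,3-dimethylhexa-3,5-dienal
Conditions: Dess–Martin periodinane, NaHCO3, CH2Cl2, 0 °C; used at once
Reagents that add atoms: none
Why: Buffered Dess–Martin oxidation is neutral and fast, so the α-methyl β,γ-unsaturated aldehyde should form without enolisation or migration of the double bond into conjugation.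

Step 7
Reactants: 9 (R,E)-2,3-dimethylhexa-3,5-dienal; 10 (4-bromobut-1-yn-1-yl)trimethylsilane
Product: 13 (5R,6R,7E)-6,7-dimethyldeca-7,9-dien-1-yn-5-ol, via Grignard reagent 11 (not isolated), via C-silyl carbinol 12 (not isolated)
Conditions: 10, Mg, THF, rt; add 9, −78 °C; then MeOH, K2CO3, rt
Reagents that add atoms: none
Why: The silyl cap lets the homopropargyl Grignard reagent form without protonating itself, its addition at −78 °C should follow the Felkin–Anh model (alkenyl group anti to the nucleophile) to favour the (5R) carbinol, carbonate methanolysis then frees the terminal alkyne, and the minor (5S) epimer is removed by chromatography.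

Step 8
Reactants: 13 (5R,6R,7E)-6,7-dimethyldeca-7,9-dien-1-yn-5-ol
Product: 14 (5R,6R,7E)-6,7-dimethyldeca-7,9-dien-1-yn-5-yl acetate
Conditions: Ac2O, pyridine, DMAP (cat.), CH2Cl2, rt
Reagents that add atoms: acetic anhydride, CC(=O)OC(C)=O
Why: DMAP-catalysed acetylation of the secondary alcohol gives an ester that is neither allylic nor propargylic, hence inert to zerovalent nickel, and that is cleaved without an extra step in step 12.

Step 9
Reactants: 14 (5R,6R,7E)-6,7-dimethyldeca-7,9-dien-1-yn-5-yl acetate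
Product: 15 (1R,2R,8aR)-1,8a-dimethyl-1,2,3,4,6,8a-hexahydronaphthalen-2-yl acetate
Conditions: Ni(cod)2 (10 mol %), P(O-2-biphenylyl)3 (30 mol %), THF, rt, slow addition of 14
Reagents that add atoms: none
Why: Zerovalent nickel, made electron-poor by the bulky aryl phosphite, binds the alkyne and the diene of 14 and couples C4 with C9 oxidatively to an η3-allyl nickelacycle, which reductively eliminates with C5–C6 bond formation and releases the catalyst; this is the known nickel-catalysed intramolecular [4+2] cycloaddition of unactivated dienynes, which runs at room temperature where a thermal Diels–Alder reaction of an unactivated alkyne with a doubly substituted diene terminus would not. Ring A closes as a six-membered ring through the four-atom tether C10–C1–C2–C3 when C4–C9 forms (exo at both the alkyne and the diene), and ring B is the six-membered cycloadduct ring itself, completed by the C5–C6 reductive elimination. The only new stereocentre, quaternary C9, is set by the chair-like tether in which the C10 methyl and the C1 acetoxy group are both equatorial, whereas the competing chair that would give the C9 epimer has both axial and puts the acetoxy group 1,3-diaxial to the C9 methyl. The (7E) diene geometry from step 4 places the tether on the outer position of the diene terminus, which a fused bicycle requires. The step needs chemoselectivity for the [4+2] path over alkyne oligomerisation, which slow addition of 14 to the catalyst should secure, and the quaternary C9 keeps the skipped diene from aromatising.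

Step 10
Reactants: 15 (1R,2R,8aR)-1,8a-dimethyl-1,2,3,4,6,8a-hexahydronaphthalen-2-yl acetate
Product: 16 (1R,2R,8aR)-1,8a-dimethyl-6-oxo-1,2,3,4,6,8a-hexahydronaphthalen-2-yl acetate
Conditions: t-BuOOH, (C5H5NH)2Cr2O7, diatomaceous earth, PhH, rt
Reagents that add atoms: tert-butyl hydroperoxide, CC(C)(C)OO
Why: Chromium-mediated tert-butyl hydroperoxide allylic oxidation attacks the weakest C–H bonds, those of the doubly allylic C6 methylene, and stops at the cross-conjugated dienone because C9 is quaternary, as known for 4,4-disubstituted cyclohexa-1,4-dienes.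

Step 11
Reactants: 16 (1R,2R,8aR)-1,8a-dimethyl-6-oxo-1,2,3,4,6,8a-hexahydronaphthalen-2-yl acetate
Product: 17 (1R,2R,7R,8R,8aR)-7,8-epoxy-1,8a-dimethyl-6-oxo-1,2,3,4,6,7,8,8a-octahydronaphthalen-2-yl acetate
Conditions: t-BuOOH, DBU, CH2Cl2, 0 °C to rt
Reagents that add atoms: tert-butyl hydroperoxide, CC(C)(C)OO
Why: In this Weitz–Scheffer nucleophilic epoxidation the peroxide anion can only add to C8 (the other β-carbon, C4, is fully substituted) and should close the oxirane on the face away from the C9 methyl, as in the 1,2-selective epoxidation of steroidal 1,4-dien-3-ones; the C7/C8 configuration is erased in step 12.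

Step 12
Reactants: 17 (1R,2R,7R,8R,8aR)-7,8-epoxy-1,8a-dimethyl-6-oxo-1,2,3,4,6,7,8,8a-octahydronaphthalen-2-yl acetate
Product: 18 (4aS,5R,6R)-3,6-dihydroxy-4a,5-dimethyl-5,6,7,8-tetrahydronaphthalen-2(4aH)-one
Conditions: LiOH, THF/H2O, rt, under argon
Reagents that add atoms: lithium hydroxide, [Li+].[OH-]
Why: Hydroxide opens the α,β-epoxy ketone at C7 and E1cB loss of the C8 oxygen gives the enolised 1,2-dione (the known base-induced epoxy ketone to diosphenol isomerisation), while the same reagent saponifies the acetate and no epimerisable or eliminable centre is yet present.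

Step 13
Reactants: 18 (4aS,5R,6R)-3,6-dihydroxy-4a,5-dimethyl-5,6,7,8-tetrahydronaphthalen-2(4aH)-one
Product: 19 (4aS,5R,6R)-3-[(tert-butyldimethylsilyl)oxy]-6-hydroxy-4a,5-dimethyl-5,6,7,8-tetrahydronaphthalen-2(4aH)-one
Conditions: TBSCl (1.05 equiv), Et3N, CH2Cl2, 0 °C
Reagents that add atoms: tert-butyldimethylsilyl chloride, CC(C)(C)[Si](C)(C)Cl
Why: The acidic, phenol-like enol hydroxyl is silylated far faster than the secondary C1 alcohol, so one equivalent of silyl chloride should protect it selectively.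

Step 14
Reactants: 19 (4aS,5R,6R)-3-[(tert-butyldimethylsilyl)oxy]-6-hydroxy-4a,5-dimethyl-5,6,7,8-tetrahydronaphthalen-2(4aH)-one
Product: 20 (4aR,5R)-3-[(tert-butyldimethylsilyl)oxy]-4a,5-dimethyl-4a,5,7,8-tetrahydronaphthalene-2,6-dione
Conditions: Dess–Martin periodinane, NaHCO3, CH2Cl2, 0 °C to rt
Reagents that add atoms: none
Why: Buffered Dess–Martin oxidation converts the C1 carbinol into the ketone under non-enolising conditions, so C10 keeps its configuration and the silyl enol ether is untouched.

Step 15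
Reactants: 20 (4aR,5R)-3-[(tert-butyldimethylsilyl)oxy]-4a,5-dimethyl-4a,5,7,8-tetrahydronaphthalene-2,6-dione
Product: 22 (4aR,5R,7R)-3-[(tert-butyldimethylsilyl)oxy]-7-hydroxy-4a,5-dimethyl-4a,5,7,8-tetrahydronaphthalene-2,6-dione, via potassium enolate 21 (not isolated)
Conditions: KN(SiMe3)2, THF, −78 °C; then 3-phenyl-2-(phenylsulfonyl)oxaziridine, −78 °C; AcOH quench
Reagents that add atoms: 3-phenyl-2-(phenylsulfonyl)oxaziridine, O=S(=O)(N1OC1c1ccccc1)c1ccccc1
Why: The amide base removes a proton kinetically from the C2 methylene (C10–H is tertiary and next to quaternary C9), and in this Davis enolate oxidation the oxaziridine should deliver oxygen to C2 axially on the face opposite the axial C9 methyl, the cold acidic quench preventing α-ketol equilibration.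

Step 16
Reactants: 22 (4aR,5R,7R)-3-[(tert-butyldimethylsilyl)oxy]-7-hydroxy-4a,5-dimethyl-4a,5,7,8-tetrahydronaphthalene-2,6-dione
Product: 23 (4aS,5R,6R,7R)-3-[(tert-butyldimethylsilyl)oxy]-6,7-dihydroxy-4a,5-dimethyl-5,6,7,8-tetrahydronaphthalen-2(4aH)-one
Conditions: Me4NBH(OAc)3, MeCN/AcOH, −20 °C
Reagents that add atoms: none
Why: In this Saksena–Evans hydroxyl-directed reduction the acetoxyborohydride bound to the C2 oxygen delivers hydride to the same face of C1, which is also the face not screened by the axial C9 methyl, so the trans-diaxial diol with the C1 hydroxyl cis to both methyls should result while the dienone, lacking a directing hydroxyl, is not reduced.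

Step 17
Reactants: 23 (4aS,5R,6R,7R)-3-[(tert-butyldimethylsilyl)oxy]-6,7-dihydroxy-4a,5-dimethyl-5,6,7,8-tetrahydronaphthalen-2(4aH)-one
Product: 24 (4aS,5R,6R,7R)-3,7-bis[(tert-butyldimethylsilyl)oxy]-6-hydroxy-4a,5-dimethyl-5,6,7,8-tetrahydronaphthalen-2(4aH)-one
Conditions: TBSCl, imidazole, DMF, rt
Reagents that add atoms: tert-butyldimethylsilyl chloride, CC(C)(C)[Si](C)(C)Cl
Why: The C1 hydroxyl is 1,3-diaxial to the C9 methyl and flanked by C10, so silylation with the bulky chloride should take place only at the more accessible C2 hydroxyl (steric differentiation of a diol).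

Step 18
Reactants: 25 (S)-2-methylbutan-1-ol
Product: 26 (S)-2-methylbutanal
Conditions: TEMPO (cat.), NaOCl, KBr (cat.), NaHCO3 buffer, CH2Cl2/H2O, 0 °C
Reagents that add atoms: none
Why: Anelli oxidation (oxoammonium-mediated) at 0 °C in a buffered two-phase system gives the aldehyde without racemising the α-centre, as established for this alcohol.

Step 19
Reactants: 26 (S)-2-methylbutanal; 27 ethyl (E)-4-(diethoxyphosphoryl)but-2-enoate
Product: 28 ethyl (2E,4E,6S)-6-methylocta-2,4-dienoate
Conditions: LiOH·H2O, 4 Å molecular sieves, THF, rt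
Reagents that add atoms: none
Why: The vinylogous Horner–Wadsworth–Emmons olefination of the γ-phosphonocrotonate under mild hydroxide–sieve conditions forms the new C=C bond E-selectively, keeps the crotonate E and should not epimerise the α-branched aldehyde.

Step 20
Reactants: 28 ethyl (2E,4E,6S)-6-methylocta-2,4-dienoate
Product: 29 (2E,4E,6S)-6-methylocta-2,4-dienoic acid
Conditions: LiOH, THF/MeOH/H2O, rt; then 1 M HCl
Reagents that add atoms: lithium hydroxide, [Li+].[OH-]
Why: Saponification of the ethyl ester is safe because the remote stereocentre is not acidic.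

Step 21
Reactants: 24 (4aS,5R,6R,7R)-3,7-bis[(tert-butyldimethylsilyl)oxy]-6-hydroxy-4a,5-dimethyl-5,6,7,8-tetrahydronaphthalen-2(4aH)-one; 29 (2E,4E,6S)-6-methylocta-2,4-dienoic acid
Product: 31 (1R,2R,3R,8aS)-3,7-bis[(tert-butyldimethylsilyl)oxy]-1,8a-dimethyl-6-oxo-1,2,3,4,6,8a-hexahydronaphthalen-2-yl (2E,4E,6S)-6-methylocta-2,4-dienoate, via mixed anhydride 30 (not isolated)
Conditions: 29, 2,4,6-Cl3C6H2COCl, Et3N, toluene, rt; then 24, DMAP, toluene, 40 °C
Reagents that add atoms: none
Why: In this Yamaguchi esterification the mixed trichlorobenzoic anhydride passes the dienoyl group on through an acylpyridinium ion reactive enough for the hindered axial C1 hydroxyl, the only free hydroxyl left.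

Step 22
Reactants: 31 (1R,2R,3R,8aS)-3,7-bis[(tert-butyldimethylsilyl)oxy]-1,8a-dimethyl-6-oxo-1,2,3,4,6,8a-hexahydronaphthalen-2-yl (2E,4E,6S)-6-methylocta-2,4-dienoate
Product: 32 Septeremophilane G, (1R,2R,3R,8aS)-3,7-dihydroxy-1,8a-dimethyl-6-oxo-1,2,3,4,6,8a-hexahydronaphthalen-2-yl (2E,4E,6S)-6-methylocta-2,4-dienoate
Conditions: HF·pyridine, pyridine, THF, 0 °C to rt
Reagents that add atoms: none
Why: Buffered fluoride desilylation cleaves both the enol and the secondary silyl ether under weakly acidic conditions that spare the dienoate and the dehydration-prone C2 carbinol, and the trans-diaxial 1,2-arrangement rules out acyl migration.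

Compound list
1 | methyl (S)-3-hydroxy-2-methylpropanoate | OC[C@H](C)C(=O)OC | starting material
2 | methyl (S)-3-[(tert-butyldimethylsilyl)oxy]-2-methylpropanoate | CC(C)(C)[Si](C)(C)OC[C@H](C)C(=O)OC | intermediate
3 | (S)-3-[(tert-butyldimethylsilyl)oxy]-2-methylpropanal | CC(C)(C)[Si](C)(C)OC[C@H](C)C=O | intermediate
4 | (R)-tert-butyldimethyl[(2-methylbut-3-yn-1-yl)oxy]silane | CC(C)(C)[Si](C)(C)OC[C@H](C)C#C | intermediate
5 | bromoethene | C=CBr | starting material
6 | [(1E,3R)-4-[(tert-butyldimethylsilyl)oxy]-2,3-dimethylbut-1-en-1-yl]dimethylalumane | CC(C)(C)[Si](C)(C)OC[C@H](C)/C(C)=C/[Al](C)C | intermediate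
7 | (R,E)-tert-butyl[(2,3-dimethylhexa-3,5-dien-1-yl)oxy]dimethylsilane | CC(C)(C)[Si](C)(C)OC[C@H](C)/C(C)=C/C=C | intermediate
8 | (R,E)-2,3-dimethylhexa-3,5-dien-1-ol | OC[C@H](C)/C(C)=C/C=C | intermediate
9 | (R,E)-2,3-dimethylhexa-3,5-dienal | O=C[C@H](C)/C(C)=C/C=C | intermediate
10 | (4-bromobut-1-yn-1-yl)trimethylsilane | C[Si](C)(C)C#CCCBr | starting material
11 | [4-(trimethylsilyl)but-3-yn-1-yl]magnesium bromide | C[Si](C)(C)C#CCC[Mg]Br | intermediate
12 | (5R,6R,7E)-6,7-dimethyl-1-(trimethylsilyl)deca-7,9-dien-1-yn-5-ol | C[Si](C)(C)C#CCC[C@@H](O)[C@H](C)/C(C)=C/C=C | intermediate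
13 | (5R,6R,7E)-6,7-dimethyldeca-7,9-dien-1-yn-5-ol | C#CCC[C@@H](O)[C@H](C)/C(C)=C/C=C | intermediate
14 | (5R,6R,7E)-6,7-dimethyldeca-7,9-dien-1-yn-5-yl acetate | C#CCC[C@@H](OC(C)=O)[C@H](C)/C(C)=C/C=C | intermediate
15 | (1R,2R,8aR)-1,8a-dimethyl-1,2,3,4,6,8a-hexahydronaphthalen-2-yl acetate | CC(=O)O[C@@H]1CCC2=CCC=C[C@]2(C)[C@H]1C | intermediate
16 | (1R,2R,8aR)-1,8a-dimethyl-6-oxo-1,2,3,4,6,8a-hexahydronaphthalen-2-yl acetate | CC(=O)O[C@@H]1CCC2=CC(=O)C=C[C@]2(C)[C@H]1C | intermediate
17 | (1R,2R,7R,8R,8aR)-7,8-epoxy-1,8a-dimethyl-6-oxo-1,2,3,4,6,7,8,8a-octahydronaphthalen-2-yl acetate (oxirane anti to the 8a-methyl) | CC(=O)O[C@@H]1CCC2=CC(=O)[C@@H]3O[C@@H]3[C@]2(C)[C@H]1C | intermediate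
18 | (4aS,5R,6R)-3,6-dihydroxy-4a,5-dimethyl-5,6,7,8-tetrahydronaphthalen-2(4aH)-one | O[C@@H]1CCC2=CC(=O)C(O)=C[C@]2(C)[C@H]1C | intermediate
19 | (4aS,5R,6R)-3-[(tert-butyldimethylsilyl)oxy]-6-hydroxy-4a,5-dimethyl-5,6,7,8-tetrahydronaphthalen-2(4aH)-one | O[C@@H]1CCC2=CC(=O)C(O[Si](C)(C)C(C)(C)C)=C[C@]2(C)[C@H]1C | intermediate
20 | (4aR,5R)-3-[(tert-butyldimethylsilyl)oxy]-4a,5-dimethyl-4a,5,7,8-tetrahydronaphthalene-2,6-dione | O=C1CCC2=CC(=O)C(O[Si](C)(C)C(C)(C)C)=C[C@]2(C)[C@H]1C | intermediate
21 | potassium C1–C2 enolate of 20 (C9 and C10 as in 20) | [K+].[O-]C1=CCC2=CC(=O)C(O[Si](C)(C)C(C)(C)C)=C[C@]2(C)[C@H]1C | intermediate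
22 | (4aR,5R,7R)-3-[(tert-butyldimethylsilyl)oxy]-7-hydroxy-4a,5-dimethyl-4a,5,7,8-tetrahydronaphthalene-2,6-dione | O=C1[C@H](O)CC2=CC(=O)C(O[Si](C)(C)C(C)(C)C)=C[C@]2(C)[C@H]1C | intermediate
23 | (4aS,5R,6R,7R)-3-[(tert-butyldimethylsilyl)oxy]-6,7-dihydroxy-4a,5-dimethyl-5,6,7,8-tetrahydronaphthalen-2(4aH)-one | O[C@H]1[C@H](O)CC2=CC(=O)C(O[Si](C)(C)C(C)(C)C)=C[C@]2(C)[C@H]1C | intermediate
24 | (4aS,5R,6R,7R)-3,7-bis[(tert-butyldimethylsilyl)oxy]-6-hydroxy-4a,5-dimethyl-5,6,7,8-tetrahydronaphthalen-2(4aH)-one | O[C@H]1[C@H](O[Si](C)(C)C(C)(C)C)CC2=CC(=O)C(O[Si](C)(C)C(C)(C)C)=C[C@]2(C)[C@H]1C | intermediate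
25 | (S)-2-methylbutan-1-ol | CC[C@H](C)CO | starting material
26 | (S)-2-methylbutanal | CC[C@H](C)C=O | intermediate
27 | ethyl (E)-4-(diethoxyphosphoryl)but-2-enoate | CCOC(=O)/C=C/CP(=O)(OCC)OCC | starting material
28 | ethyl (2E,4E,6S)-6-methylocta-2,4-dienoate | CC[C@H](C)/C=C/C=C/C(=O)OCC | intermediate
29 | (2E,4E,6S)-6-methylocta-2,4-dienoic acid | CC[C@H](C)/C=C/C=C/C(=O)O | intermediate
30 | (2E,4E,6S)-6-methylocta-2,4-dienoic 2,4,6-trichlorobenzoic anhydride | CC[C@H](C)/C=C/C=C/C(=O)OC(=O)c1c(Cl)cc(Cl)cc1Cl | intermediate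
31 | (1R,2R,3R,8aS)-3,7-bis[(tert-butyldimethylsilyl)oxy]-1,8a-dimethyl-6-oxo-1,2,3,4,6,8a-hexahydronaphthalen-2-yl (2E,4E,6S)-6-methylocta-2,4-dienoate | CC[C@H](C)/C=C/C=C/C(=O)O[C@H]1[C@H](O[Si](C)(C)C(C)(C)C)CC2=CC(=O)C(O[Si](C)(C)C(C)(C)C)=C[C@]2(C)[C@H]1C | intermediate
32 | Septeremophilane G, (1R,2R,3R,8aS)-3,7-dihydroxy-1,8a-dimethyl-6-oxo-1,2,3,4,6,8a-hexahydronaphthalen-2-yl (2E,4E,6S)-6-methylocta-2,4-dienoate | CC[C@H](C)/C=C/C=C/C(=O)O[C@H]1[C@H](O)CC2=CC(=O)C(O)=C[C@]2(C)[C@H]1C | target

Total step count: 22. Longest linear sequence: 19 (steps 1–17, 21 and 22); the side-chain acid takes steps 18–20.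

Steps most likely to fail

1. Step 9. The free terminal alkyne may oligomerise or form nickel acetylides faster than it couples with the hindered, doubly substituted diene terminus, and any (5S) acetate carried along would cyclise toward the C9 epimer. The fallback sets out from 9 and 10 and comes back at 15. The Grignard addition of step 7 is worked up without the carbonate treatment, so that the (5R) C-silyl carbinol 12 is isolated and purified. Acetylation (Ac2O, pyridine, DMAP) gives (5R,6R,7E)-6,7-dimethyl-1-(trimethylsilyl)deca-7,9-dien-1-yn-5-yl acetate F1. Its capped alkyne cannot give acetylides or trimerise and belongs to the substrate class on which the nickel–phosphite [4+2] cycloaddition is best behaved. Cyclisation under the step 9 conditions should give (1R,2R,8aR)-1,8a-dimethyl-5-(trimethylsilyl)-1,2,3,4,6,8a-hexahydronaphthalen-2-yl acetate F2. Ipso-protodesilylation of the vinylsilane (CF3CO2H, CH2Cl2, 0 °C) then returns 15.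

2. Step 21. Acylation of the C1 hydroxyl, which is axial, 1,3-diaxial to the C9 methyl and flanked by C10 and the C2 silyl ether, may be so slow that the activated dienoic acid isomerises or decomposes first. The fallback sets out from 24 and comes back at 31. The alcohol is acylated with the small, unconjugated and more electrophilic diethylphosphonoacetic acid (DCC, DMAP, CH2Cl2) to give (1R,2R,3R,8aS)-3,7-bis[(tert-butyldimethylsilyl)oxy]-1,8a-dimethyl-6-oxo-1,2,3,4,6,8a-hexahydronaphthalen-2-yl 2-(diethoxyphosphoryl)acetate F4. A Horner–Wadsworth–Emmons olefination (LiCl, i-Pr2NEt, MeCN, rt) with (S,E)-4-methylhex-2-enal F5, made from 26 and (triphenylphosphoranylidene)acetaldehyde, then builds the (2E,4E)-dienoate on the substrate and gives 31.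

3. Step 12. Hydroxide may open the oxirane of 17 only slowly at C7, because it must approach syn to the C9 methyl, which would leave the diosphenolate exposed to air oxidation or benzilic-acid-type ring contraction. The fallback sets out from 16 and comes back at 18. Dihydroxylation with OsO4 (cat.) and N-methylmorpholine N-oxide in acetone/H2O should take place at the less hindered C7=C8 bond and give (1R,2R,7R,8R,8aR)-7,8-dihydroxy-1,8a-dimethyl-6-oxo-1,2,3,4,6,7,8,8a-octahydronaphthalen-2-yl acetate F3. K2CO3 in MeOH at rt then removes the acetate and eliminates the C8 hydroxyl through the C6 enolate (E1cB) to give 18, with no nucleophilic attack on the ring needed.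

Further compounds
F1 | step 9 | (5R,6R,7E)-6,7-dimethyl-1-(trimethylsilyl)deca-7,9-dien-1-yn-5-yl acetate | C[Si](C)(C)C#CCC[C@@H](OC(C)=O)[C@H](C)/C(C)=C/C=C
F2 | step 9 | (1R,2R,8aR)-1,8a-dimethyl-5-(trimethylsilyl)-1,2,3,4,6,8a-hexahydronaphthalen-2-yl acetate | CC(=O)O[C@@H]1CCC2=C([Si](C)(C)C)CC=C[C@]2(C)[C@H]1C
F3 | step 12 | (1R,2R,7R,8R,8aR)-7,8-dihydroxy-1,8a-dimethyl-6-oxo-1,2,3,4,6,7,8,8a-octahydronaphthalen-2-yl acetate | CC(=O)O[C@@H]1CCC2=CC(=O)[C@H](O)[C@H](O)[C@]2(C)[C@H]1C
F4 | step 21 | (1R,2R,3R,8aS)-3,7-bis[(tert-butyldimethylsilyl)oxy]-1,8a-dimethyl-6-oxo-1,2,3,4,6,8a-hexahydronaphthalen-2-yl 2-(diethoxyphosphoryl)acetate | CCOP(=O)(OCC)CC(=O)O[C@H]1[C@H](O[Si](C)(C)C(C)(C)C)CC2=CC(=O)C(O[Si](C)(C)C(C)(C)C)=C[C@]2(C)[C@H]1C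
F5 | step 21 | (S,E)-4-methylhex-2-enal | CC[C@H](C)/C=C/C=O
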